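The runs were computed for substances that don't exist.

For whoever takes over the bench: west is the flask to watch. Substrate and first nucleophile stand together from the start, and second nucleophile comes in by pump over 8.00 min.

| setting | autumn | dawn | dusk | summer | south | north-east | west | east |
|---|---|---|---|---|---|---|---|---|
| substrate | 35 mM | 35 mM | 35 mM | 52 mM | 35 mM (fed, over 8.00 min) | 35 mM | 35 mM | 35 mM |
| first nucleophile | 33.2 mM | 46 mM | 73 mM | 33.2 mM | 33.2 mM | 33.2 mM | 33.2 mM | 33.2 mM |
| second nucleophile | 31.5 mM | 31.5 mM | 31.5 mM | 31.5 mM | 31.5 mM | 31.5 mM | 31.5 mM (fed, over 8.00 min) | 31.5 mM |
| protic impurity | 1.75 mM | 1.75 mM | 1.75 mM | 1.75 mM | 1.75 mM | 1.75 mM | 1.75 mM | 1.75 mM |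
| remark | run made earlier | run made earlier | run made earlier | run made earlier | a stirred flask in which substrate is dosed at a steady rate over 8.00 min without added volume, worked up at 10 min | one stirred flow tank at steady state, fed with the mixture as stated, mean residence time 10 min | a stirred flask in which second nucleophile is dosed at a steady rate over 8.00 min without added volume, worked up at 10 min | everything together in a closed stirred flask, run for 10 min |
| time |  |  |  |  | 10 min |  | 10 min | 10 min |

| run | time / min | target / % | other capture product / % |
|---|---|---|---|
| autumn | 2.50 | 17.9 | 21.4 |
| autumn | 5.00 | 28.7 | 33.3 |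
| autumn | 8.00 | 38.9 | 40.1 |
| autumn | 10.0 | 41.5 | 42.2 |
| dawn | 0.500 | 4.2 | 3.8 |
| dawn | 1.00 | 8.3 | 8.7 |
| dawn | 2.50 | 21.2 | 19.1 |
| dawn | 6.00 | 39.0 | 31.1 |
| dusk | 1.50 | 17.7 | 10.4 |
| dusk | 3.00 | 32.0 | 18.0 |
| dusk | 5.00 | 44.1 | 22.5 |
| dusk | 6.00 | 49.9 | 25.0 |
| summer | 1.50 | 10.9 | 13.5 |
| summer | 3.00 | 19.6 | 22.8 |
| summer | 5.00 | 28.9 | 31.5 |
| summer | 6.00 | 32.7 | 33.3 |

(each reading ± 0.5 percentage points)

- the stated concentrations are those of everything mixed, before any reaction; amounts are the same in each set-up
- steps thought possible: substrate <-> intermediate; first nucleophile + intermediate -> target; second nucleophile + intermediate -> other capture product; second nucleophile <-> dormant form; second nucleophile + protic impurity -> quenched reagent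
- the feed brings no volume worth counting
- the earlier runs were made in a closed, stirred flask

1. the set-up with the highest share of target in all that became target or other capture product, at the outlet or at the end ("none" if the first two lie within 2 percentage points) (south / north-east / west / east / none)
2. share of target in all that became target or other capture product, at the outlet or at the end, south
3. share of target in all that became target or other capture product, at the outlet or at the end, north-east
4. share of target in all that became target or other capture product, at the outlet or at the end, west
5. share of target in all that became target or other capture product, at the outlet or at the end, east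

Both nucleophiles compete for one intermediate. The carried quantity is the capture ratio (a selectivity factor): the odds of target over other capture product, divided by c(first nucleophile)/c(second nucleophile). The first dusk reading, at 1.50 min, gives 0.734.

Autumn has the charges of east and ends at odds of 0.983. Its felt nucleophile ratio is therefore 1.34, higher than the charged 1.05. By 10.0 min, autumn has turned 83.7% of its substrate into the two products. West should stand near that, with substrate still in it.

A steady feed supplies, averaged over the feed, half the charge of second nucleophile. With charged levels otherwise, this reckoning gives a west share of 60.8%. Doubling autumn's odds instead gives 1.97, a share of 66.3%. So the pump is not to be hurried: the undosed autumn flask has odds lower than these.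

The forecast names west, with 65% (60% to 70%) there against 50.5% south, 51% north-east and 49.7% east: "West keeps the second nucleophile scarce early, while the first is plentiful".

West gives 63.4%, against 52.7% south, 52.2% north-east and 49.9% east.

    substrate ⇌ intermediate (K = 0.260, k = 0.300 min⁻¹)
    first nucleophile + intermediate → target (k = 50.0 M⁻¹ min⁻¹)
    second nucleophile + intermediate → other capture product (k = 74.0 M⁻¹ min⁻¹)
    second nucleophile ⇌ dormant form (K = 4.10, k = 0.0540 min⁻¹)
    second nucleophile + protic impurity → quenched reagent (k = 16.0 M⁻¹ min⁻¹)

At 10.0 min, west holds 52.0% target, 30.0% other capture product and 16.3% substrate. For the flask like west with 83 mM of first nucleophile, the capture ratio read from the dusk run and half the charge of second nucleophile give odds of 3.87, a share of 79.5%. That flask gives 83.2%.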